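The runs were computed from invented constants, noise included.

In the teal run at 120 s the readings of starting material, 27.7%, and target, 50.7%, leave a gap of 21.6% of the charge, and the green run at 120 s leaves 19.3%.

| flask | starting material | second substrate | free catalyst | remark | time |
|---|---|---|---|---|---|
| teal | 0.25 M | 0.0057 M (in portions, 2) | 6.2 mM | run made earlier; portions every 12 s |  |
| green | 0.25 M | 0.65 M (in portions, 2) | 6.2 mM | run made earlier; portions every 12 s |  |
| zeta | 0.25 M | 0.0100 M (in portions, 2) | 6.2 mM | the portions of second substrate follow each other after 12 s, the first at the start | 3.0 min |
| beta | 0.25 M | 0.0300 M (in portions, 2) | 6.2 mM | the portions of second substrate follow each other after 12 s, the first at the start | 3.0 min |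
| delta | 0.25 M | 0.0800 M (in portions, 2) | 6.2 mM | the portions of second substrate follow each other after 12 s, the first at the start | 3.0 min |
| eta | 0.25 M | 0.250 M (in portions, 2) | 6.2 mM | the portions of second substrate follow each other after 12 s, the first at the start | 3.0 min |
| alpha | 0.25 M | 0.800 M (in portions, 2) | 6.2 mM | the portions of second substrate follow each other after 12 s, the first at the start | 3.0 min |

| run | time / s | target / % | starting material / % |
|---|---|---|---|
| teal | 12.0 | 6.7 | 87.3 |
| teal | 30.0 | 16.6 | 72.3 |
| teal | 60.0 | 29.8 | 51.7 |
| teal | 90.0 | 41.2 | 37.5 |
| teal | 120 | 50.7 | 27.7 |
| green | 12.0 | 5.4 | 90.0 |
| green | 30.0 | 12.1 | 80.6 |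
| green | 60.0 | 20.7 | 65.4 |
| green | 90.0 | 28.8 | 54.3 |
| green | 120 | 35.6 | 45.1 |

(each reading ± 0.3 percentage points)

- a reading or a percentage of target counts all its forms, free or not
- the concentration of target that is asked is that of its free form alone
- "hardly changes" means that all values lie within two and a half points (for a concentration: within two and a half percent of the largest)
- a reading of starting material is of its free form alone

- [target] (only what is free in solution) at the end for zeta, beta, delta, eta, alpha, in this order
- how that number moves from the first to the last of them (hardly changes / rises all the way / rises, then falls / falls all the way / falls, then rises)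

I read the gap as a bound pair of one starting material and one target. The target reading counts such a pair once and the starting material reading does not count it, so the gap measures the pair. Material held on the catalyst also falls into the gap; the catalyst charge is 2.48% of the starting material, and I neglect it. Free target is then the target reading minus the gap.

If the pair stands in equilibrium, one number should describe both runs. I call it the holding constant H: the pair divided by the product of free starting material and free target 10.7 L mol⁻¹. That value comes from teal. Green, with 114 times the second substrate, independently gives 10.5 L mol⁻¹. The two differ by 0.200 L mol⁻¹, about what a scatter of 0.3 percentage points per reading allows, so I trust their mean, 10.6 L mol⁻¹.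

The charge balance then gives a rule. Writing a for free starting material and p for free target, and counting each pair as the 2 molecules it holds, the charge is a + p + 2Hap, so p = (charge − a)/(1 + 2Ha). As a rises, p falls.

Starting material decays at 0.0104 s⁻¹ in teal's last stretch and 0.00619 s⁻¹ in green's, so more second substrate leaves more of it. Extending teal to 3.0 min for zeta, its near neighbour, gives a of 0.0371 M, which is 14.8% of the charge, and p of 0.119 M. Extending green the same way gives 0.0650 M, and I expect alpha, with more second substrate, a little below that. My row therefore falls all the way.

The forecast gives 0.163 M, 0.161 M, 0.157 M, 0.144 M and 0.113 M, shape falls all the way, with the words “Catalyst-bound target is at most a few mM, and the data can't resolve it, so I neglect it.”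

The flasks give 0.113 M, 0.111 M, 0.106 M, 0.0898 M and 0.0589 M, shape falls all the way.

    starting material + target ⇌ idle adduct, settled at all times (K = 10.3 L mol⁻¹)
    catalyst intermediate B → free catalyst + second product (k = 0.279 s⁻¹)
    starting material + free catalyst ⇌ catalyst intermediate A (K = 6.46 L mol⁻¹, k = 35.6 L mol⁻¹ s⁻¹)
    catalyst intermediate A → free catalyst + target (k = 0.388 s⁻¹)
    second substrate + free catalyst ⇌ catalyst intermediate B (K = 2.80 L mol⁻¹, k = 3.27 L mol⁻¹ s⁻¹)

The pair is the idle adduct, in the usual term an off-cycle reservoir. Zeta's simulated starting material, 16.2%, put into the rule gives 0.113 M against 0.113 M, so my miss lies in the extended curve, not in H. On alpha, simulated starting material of 34.3% gives 0.0582 M against 0.0589 M. The joining is one part of what holds alpha's free target down: without it, alpha ends at 0.127 M instead of 0.0589 M. Another part is the undoing of catalyst intermediate A into starting material and free catalyst, acting together with the time allowed: without the undoing alpha ends at 0.225 M, and by 30.0 min its free target stands at 0.249 M.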